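## Retrosynthetic overview

1. Numbering: ring A is the cyclohexane C1–C2–C3–C4(Me2)–C5–C10; C5 bears the chain C6–C7–C8(=O)–CH3, C10 bears a methyl and the C9 ketone, and C11–C15 is the 3-methylpentanoate arm (C13 methyl, C15 ester carbon). The plan rests on ring A being the α-ionone skeleton short of only C9, which must sit on C10 cis to the C5 chain.
2. Endgame disconnections: the acetate (selective acylation of the primary glycerol hydroxyl), the C15 glyceryl ester ((S)-solketal), and C9–C11 (a C11–C15 alkyllithium from (R)-citronellol added to the C9 aldehyde, then oxidation).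
3. Key disconnection C9–C10: a [2,3]-Wittig–Still shift of the (tributylstannyl)methyl ether of the C2 allylic alcohol, oxygen cis to the C5 chain, delivers CH2OH to C10 on that same face and moves the alkene from C1=C10 to C1=C2.
4. The cis-cyclohexenol comes from (S)-dihydro-α-ionone ethylene ketal by allylic oxidation at C2 and catalyst-controlled reduction; (S)-α-ionone comes from racemic α-ionone through lipase resolution of α-ionol.
5. Ring order: ring A is carried from α-ionone and no ring of the target is formed in the route; the two dioxolanes are protecting groups only.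

Key step: step 12

Assumption: the α-ionol 4-nitrobenzoate that crystallises in step 2 is taken to be the racemate with carbinol (R) paired with ring (S) (the pair drawn for 3); if the other racemate crystallises, the unreacted alcohol of step 4 carries the (S) ring instead and enters step 6 directly.

## Route

Step 1
Reactants: 1 α-ionone, racemic (E)-4-(2,6,6-trimethylcyclohex-2-en-1-yl)but-3-en-2-one
Product: 2 α-ionol, (E)-4-(2,6,6-trimethylcyclohex-2-en-1-yl)but-3-en-2-ol, both racemic diastereomers
Conditions: NaBH4, CeCl3·7H2O, MeOH, 0 °C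
Reagents that add atoms: none
Why: Luche reduction should give clean 1,2-reduction of the enone; the carbinol centre forms without control, which is acceptable because the diastereomers are separated in step 2.

Step 2
Reactants: 2 α-ionol (diastereomer mixture)
Product: 3 rac-(2R,3E)-4-[(1S)-2,6,6-trimethylcyclohex-2-en-1-yl]but-3-en-2-yl 4-nitrobenzoate, one racemic diastereomer
Conditions: 4-nitrobenzoyl chloride, pyridine, DMAP (cat.), CH2Cl2, 0 °C to rt; fractional crystallisation from hexane
Reagents that add atoms: 4-nitrobenzoyl chloride, O=C(Cl)c1ccc(cc1)[N+](=O)[O-]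
Why: Acylation of the secondary alcohol (nucleophilic acyl substitution) gives crystalline esters, and fractional crystallisation should separate one racemic diastereomer; no stereocentre is formed or touched.

Step 3
Reactants: 3 racemic 4-nitrobenzoate
Product: 4 rac-(2R,3E)-4-[(1S)-2,6,6-trimethylcyclohex-2-en-1-yl]but-3-en-2-ol, racemic single diastereomer of α-ionol
Conditions: K2CO3 (cat.), MeOH, rt
Reagents that add atoms: none
Why: Base-catalysed transesterification of the activated aryl ester should free the alcohol without touching either stereocentre.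

Step 4
Reactants: 4 racemic single-diastereomer α-ionol
Product: 5 (2R,3E)-4-[(1S)-2,6,6-trimethylcyclohex-2-en-1-yl]but-3-en-2-yl acetate
Conditions: lipase PS (Burkholderia cepacia), vinyl acetate, t-BuOMe, rt, stopped near half conversion; chromatography
Reagents that add atoms: vinyl acetate, CC(=O)OC=C
Why: Lipase-catalysed kinetic resolution by irreversible transesterification: the enzyme should acylate only the (R)-carbinol (methyl as the medium and alkenyl as the large substituent), which in this racemate is tied to the (S) ring centre C5, while the mirror-image alcohol stays unreacted and is removed.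

Step 5
Reactants: 5 (R,S)-acetate
Product: 6 (2R,3E)-4-[(1S)-2,6,6-trimethylcyclohex-2-en-1-yl]but-3-en-2-ol
Conditions: K2CO3 (cat.), MeOH, rt
Reagents that add atoms: none
Why: Mild methanolysis of the acetate should leave both stereocentres untouched.

Step 6
Reactants: 6 enantiopure α-ionol
Product: 7 (S)-α-ionone, (3E)-4-[(1S)-2,6,6-trimethylcyclohex-2-en-1-yl]but-3-en-2-one
Conditions: MnO2, CH2Cl2, rt
Reagents that add atoms: none
Why: MnO2 oxidation of the allylic alcohol is neutral, so the doubly allylic C5–H is not deprotonated and neither racemisation nor isomerisation to β-ionone should occur.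

Step 7
Reactants: 7 (S)-α-ionone
Product: 9 (S)-dihydro-α-ionone [4-[(1S)-2,6,6-trimethylcyclohex-2-en-1-yl]butan-2-one], via triethylsilyl enol ether 8 (not isolated)
Conditions: Et3SiH, RhCl(PPh3)3 (cat.), benzene, 50 °C; then 1 M HCl, acetone, 0 °C
Reagents that add atoms: none
Why: Rhodium-catalysed 1,4-hydrosilylation of the enone with a monohydrosilane should reduce only the conjugated C=C, and hydrolysis of the silyl enol ether gives the saturated ketone with the ring alkene and C5 untouched.

Step 8
Reactants: 9 (S)-dihydro-α-ionone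
Product: 10 2-methyl-2-{2-[(1S)-2,6,6-trimethylcyclohex-2-en-1-yl]ethyl}-1,3-dioxolane
Conditions: ethylene glycol, PPTS, benzene, reflux (Dean–Stark)
Reagents that add atoms: ethylene glycol, OCCO
Why: Acid-catalysed ketalisation driven by azeotropic removal of water; the weak acid should leave the trisubstituted ring alkene in place.

Step 9
Reactants: 10 ketal
Product: 12 (4S)-3,5,5-trimethyl-4-[2-(2-methyl-1,3-dioxolan-2-yl)ethyl]cyclohex-2-en-1-one, via allylic tert-butyl peroxide 11 (not isolated)
Conditions: Rh2(cap)4 (dirhodium tetracaprolactamate, cat.), t-BuOOH (decane solution), K2CO3, CH2Cl2, rt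
Reagents that add atoms: tert-butyl hydroperoxide, CC(C)(C)OO
Why: Radical allylic oxidation: the tert-butylperoxyl radical should abstract hydrogen from the secondary allylic C2 rather than from the tertiary C5–H shielded by the gem-dimethyl group and the chain, the allyl radical is trapped at C2 as the mixed peroxide, and base-induced Kornblum–DeLaMare elimination gives the C2 enone, the dioxolane being stable to these basic conditions.

Step 10
Reactants: 12 enone
Product: 13 (1R,4S)-3,5,5-trimethyl-4-[2-(2-methyl-1,3-dioxolan-2-yl)ethyl]cyclohex-2-en-1-ol (hydroxyl cis to the side chain)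
Conditions: (S)-2-methyl-CBS-oxazaborolidine, catecholborane, toluene, −78 °C; MeOH, then aq. NaOH work-up
Reagents that add atoms: none
Why: Corey–Bakshi–Shibata reduction: the catalyst binds the carbonyl oxygen anti to the alkene arm (the large group) and delivers hydride to one face, which should give the (R)-carbinol at C2, i.e. oxygen cis to the C5 chain; the substrate's own bias is expected to be small because one face is screened by the axial C4 methyl and the other by the pseudoaxial chain, and any trans epimer is removed by chromatography.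

Step 11
Reactants: 13 cis-cyclohexenol; 14 tributyl(iodomethyl)stannane
Product: 16 tributyl({[(1R,4S)-3,5,5-trimethyl-4-[2-(2-methyl-1,3-dioxolan-2-yl)ethyl]cyclohex-2-en-1-yl]oxy}methyl)stannane, via potassium alkoxide 15 (not isolated)
Conditions: KH, THF, 0 °C; then 14, 0 °C to rt
Reagents that add atoms: none
Why: Williamson etherification of the potassium alkoxide with the primary iodide; the C2–O bond is not broken, so the cis configuration is kept.

Step 12
Reactants: 16 stannylmethyl ether
Product: 18 [(1R,6S)-1,5,5-trimethyl-6-[2-(2-methyl-1,3-dioxolan-2-yl)ethyl]cyclohex-2-en-1-yl]methanol (hydroxymethyl cis to the side chain), via alkoxymethyllithium 17 (not isolated)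
Conditions: n-BuLi, THF, −78 to −20 °C; then H2O
Reagents that add atoms: none
Why: Tin–lithium exchange with n-BuLi gives the α-alkoxymethyllithium 17, whose carbanion carbon (C9) bonds to C10 while the C2–O bond breaks in a concerted, suprafacial [2,3]-sigmatropic shift through a five-membered envelope transition state (C9, O, C2, C1, C10), leaving the alkene at C1=C2 and the oxygen as the C9 alkoxide. The closest known reaction type is the Wittig–Still rearrangement of stannylmethyl ethers of 3-methylcyclohex-2-enols, which places a hydroxymethyl group on a fully substituted ring carbon. No ring is closed, so there is no mode of closure to specify; one skeletal bond (C9–C10) and one stereocentre (C10) are formed. The C10 configuration is controlled by the C2 carbinol centre: the new bond forms on the face from which the oxygen leaves, so the C2 oxygen cis to the C5 chain becomes C9 cis to C6, i.e. (R) at C10. The step needs the [2,3] path to beat the [1,2] shift and simple proton quench, and needs complete suprafacial transfer; the half-chair with the C2–O bond pseudoaxial is reachable (at the cost of a pseudoequatorial C5 chain and a syn-axial C4 methyl), the intramolecular delivery tolerates the neopentyl-like terminus, and low temperature disfavours the radical-pair [1,2] route.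

Step 13
Reactants: 18 homoallylic alcohol
Product: 19 [(1R,2S)-1,3,3-trimethyl-2-[2-(2-methyl-1,3-dioxolan-2-yl)ethyl]cyclohexyl]methanol
Conditions: H2 (1 atm), 10% Pd/C, EtOAc, rt
Reagents that add atoms: none
Why: Heterogeneous hydrogenation of the cis-disubstituted C1=C2 alkene creates no stereocentre, and the ketal is inert under neutral conditions.

Step 14
Reactants: 19 saturated alcohol
Product: 20 (1R,2S)-1,3,3-trimethyl-2-[2-(2-methyl-1,3-dioxolan-2-yl)ethyl]cyclohexane-1-carbaldehyde
Conditions: Dess–Martin periodinane, pyridine, CH2Cl2, 0 °C to rt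
Reagents that add atoms: none
Why: Dess–Martin oxidation of the neopentyl primary alcohol stops at the aldehyde, the pyridine buffer protects the ketal, and the aldehyde has no α-hydrogen so C10 cannot epimerise.

Step 15
Reactants: 21 (R)-citronellol
Product: 22 tert-butyl{[(3R)-3,7-dimethyloct-6-en-1-yl]oxy}diphenylsilane
Conditions: TBDPSCl, imidazole, CH2Cl2, rt
Reagents that add atoms: tert-butyl(chloro)diphenylsilane, CC(C)(C)[Si](Cl)(c1ccccc1)c1ccccc1
Why: Silylation of the primary alcohol; the TBDPS ether is chosen to survive the radical iodination, tert-butyllithium and the later oxidations.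

Step 16
Reactants: 22 citronellyl silyl ether
Product: 23 (4R)-6-[(tert-butyldiphenylsilyl)oxy]-4-methylhexanoic acid
Conditions: NaIO4, KMnO4 (cat.), t-BuOH/aq. phosphate buffer (pH 7.5), rt; then dilute HCl
Reagents that add atoms: sodium periodate, [Na+].[O-]I(=O)(=O)=O
Why: Lemieux–von Rudloff oxidative cleavage of the trisubstituted alkene should give the carboxylic acid and acetone, the methyl-bearing stereocentre being remote from the reacting carbons.

Step 17
Reactants: 23 acid
Product: 24 tert-butyl{[(3S)-5-iodo-3-methylpentyl]oxy}diphenylsilane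
Conditions: PhI(OAc)2, iodine, cyclohexane, hν (tungsten lamp), reflux
Reagents that add atoms: iodine, [I][I]
Why: Photochemical iododecarboxylation (a Hunsdiecker-type radical chain): the acyloxy radical loses CO2 and the primary alkyl radical should be trapped by iodine faster than it can abstract hydrogen intramolecularly; the stereocentre is not at the radical carbon, and its descriptor becomes (S) only because iodine raises the priority of that arm.

Step 18
Reactants: 24 iodide; 20 aldehyde
Product: 26 (4R)-6-[(tert-butyldiphenylsilyl)oxy]-4-methyl-1-{(1R,2S)-1,3,3-trimethyl-2-[2-(2-methyl-1,3-dioxolan-2-yl)ethyl]cyclohexyl}hexan-1-ol (both C9 epimers), via alkyllithium 25 (not isolated)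
Conditions: 24, t-BuLi (2 equiv), Et2O/pentane, −78 °C; then 20, −78 to 0 °C; then H2O
Reagents that add atoms: none
Why: Lithium–iodine exchange followed by 1,2-addition of the primary alkyllithium to the non-enolisable aldehyde forms the C9–C11 bond; the C9 carbinol centre forms as a mixture, which does not matter because it is oxidised in step 19.

Step 19
Reactants: 26 secondary alcohol
Product: 27 (4R)-6-[(tert-butyldiphenylsilyl)oxy]-4-methyl-1-{(1R,2S)-1,3,3-trimethyl-2-[2-(2-methyl-1,3-dioxolan-2-yl)ethyl]cyclohexyl}hexan-1-one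
Conditions: Dess–Martin periodinane, pyridine, CH2Cl2, rt
Reagents that add atoms: none
Why: Dess–Martin oxidation converts the hindered secondary alcohol into the C9 ketone and removes the uncontrolled stereocentre; C10 is quaternary and cannot epimerise.

Step 20
Reactants: 27 silyl ether ketone
Product: 28 (4R)-6-hydroxy-4-methyl-1-{(1R,2S)-1,3,3-trimethyl-2-[2-(2-methyl-1,3-dioxolan-2-yl)ethyl]cyclohexyl}hexan-1-one
Conditions: Bu4NF, THF, rt
Reagents that add atoms: none
Why: Fluoride-induced desilylation frees the C15 primary alcohol, and the ketal and the hindered ketone are stable to it.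

Step 21
Reactants: 28 hydroxy ketone
Product: 30 (3R)-3-methyl-6-oxo-6-{(1R,2S)-1,3,3-trimethyl-2-[2-(2-methyl-1,3-dioxolan-2-yl)ethyl]cyclohexyl}hexanoic acid, via aldehyde 29 (not isolated)
Conditions: TEMPO (cat.), NaOCl (cat.), NaClO2, MeCN/phosphate buffer (pH 6.7), 35 °C
Reagents that add atoms: sodium chlorite, [Na+].[O-]Cl=O
Why: TEMPO-catalysed oxidation of the primary alcohol to the aldehyde and chlorite oxidation to the acid at near-neutral pH should spare the dioxolane; C13 is β to the new carbonyl and is not epimerisable.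

Step 22
Reactants: 30 acid; 31 (S)-solketal
Product: 32 [(4R)-2,2-dimethyl-1,3-dioxolan-4-yl]methyl (3R)-3-methyl-6-oxo-6-{(1R,2S)-1,3,3-trimethyl-2-[2-(2-methyl-1,3-dioxolan-2-yl)ethyl]cyclohexyl}hexanoate
Conditions: DCC, DMAP (cat.), CH2Cl2, 0 °C to rt
Reagents that add atoms: none
Why: Steglich esterification of the acid with the primary alcohol; the glycerol stereocentre is not involved, and its descriptor changes from (S) to (R) only through the priority rules.

Step 23
Reactants: 32 bis-acetal ester
Product: 33 (2R)-2,3-dihydroxypropyl (3R)-3-methyl-6-oxo-6-[(1R,2S)-1,3,3-trimethyl-2-(3-oxobutyl)cyclohexyl]hexanoate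
Conditions: 1 M HCl, THF, 0 °C to rt
Reagents that add atoms: water, O
Why: Acid-catalysed acetal hydrolysis removes the C8 dioxolane and the acetonide in one operation; low temperature and short contact should keep acyl migration on the glycerol and aldol condensation of the 1,6-diketone in check.

Step 24
Reactants: 33 diol
Product: 34 (2R)-3-acetoxy-2-hydroxypropyl (3R)-3-methyl-6-oxo-6-[(1R,2S)-1,3,3-trimethyl-2-(3-oxobutyl)cyclohexyl]hexanoate (the target)
Conditions: AcCl, 2,4,6-collidine, CH2Cl2, −78 °C
Reagents that add atoms: acetyl chloride, CC(Cl)=O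
Why: Selective acylation: with the hindered base at low temperature the primary hydroxyl should be acetylated well ahead of the secondary one, giving the 1,3-diacylglycerol without touching the glycerol stereocentre.

## Compound list

1 | α-ionone, racemic (E)-4-(2,6,6-trimethylcyclohex-2-en-1-yl)but-3-en-2-one | CC(=O)/C=C/C1C(C)(C)CCC=C1C | starting material
2 | α-ionol, (E)-4-(2,6,6-trimethylcyclohex-2-en-1-yl)but-3-en-2-ol, mixture of the two racemic diastereomers | CC(O)/C=C/C1C(C)(C)CCC=C1C | intermediate
3 | rac-(2R,3E)-4-[(1S)-2,6,6-trimethylcyclohex-2-en-1-yl]but-3-en-2-yl 4-nitrobenzoate (racemate; the enantiomer carried on is drawn) | C[C@@H](OC(=O)c1ccc(cc1)[N+](=O)[O-])/C=C/[C@H]2C(C)(C)CCC=C2C | intermediate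
4 | rac-(2R,3E)-4-[(1S)-2,6,6-trimethylcyclohex-2-en-1-yl]but-3-en-2-ol (racemate; the enantiomer carried on is drawn) | C[C@@H](O)/C=C/[C@H]1C(C)(C)CCC=C1C | intermediate
5 | (2R,3E)-4-[(1S)-2,6,6-trimethylcyclohex-2-en-1-yl]but-3-en-2-yl acetate | C[C@@H](OC(C)=O)/C=C/[C@H]1C(C)(C)CCC=C1C | intermediate
6 | (2R,3E)-4-[(1S)-2,6,6-trimethylcyclohex-2-en-1-yl]but-3-en-2-ol (single enantiomer) | C[C@@H](O)/C=C/[C@H]1C(C)(C)CCC=C1C | intermediate
7 | (S)-α-ionone, (3E)-4-[(1S)-2,6,6-trimethylcyclohex-2-en-1-yl]but-3-en-2-one | CC(=O)/C=C/[C@H]1C(C)(C)CCC=C1C | intermediate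
8 | triethyl({4-[(1S)-2,6,6-trimethylcyclohex-2-en-1-yl]but-2-en-2-yl}oxy)silane (enol ether, E/Z mixture, formed in situ) | CC(O[Si](CC)(CC)CC)=CC[C@H]1C(C)(C)CCC=C1C | intermediate
9 | (S)-dihydro-α-ionone, 4-[(1S)-2,6,6-trimethylcyclohex-2-en-1-yl]butan-2-one | CC(=O)CC[C@H]1C(C)(C)CCC=C1C | intermediate
10 | 2-methyl-2-{2-[(1S)-2,6,6-trimethylcyclohex-2-en-1-yl]ethyl}-1,3-dioxolane | CC2(CC[C@H]1C(C)(C)CCC=C1C)OCCO2 | intermediate
11 | 2-{2-[(1S)-4-(tert-butylperoxy)-2,6,6-trimethylcyclohex-2-en-1-yl]ethyl}-2-methyl-1,3-dioxolane (C2 epimers, formed in situ) | CC2(CC[C@H]1C(C)(C)CC(OOC(C)(C)C)C=C1C)OCCO2 | intermediate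
12 | (4S)-3,5,5-trimethyl-4-[2-(2-methyl-1,3-dioxolan-2-yl)ethyl]cyclohex-2-en-1-one | CC2(CC[C@H]1C(C)(C)CC(=O)C=C1C)OCCO2 | intermediate
13 | (1R,4S)-3,5,5-trimethyl-4-[2-(2-methyl-1,3-dioxolan-2-yl)ethyl]cyclohex-2-en-1-ol (OH cis to the chain) | CC2(CC[C@H]1C(C)(C)C[C@@H](O)C=C1C)OCCO2 | intermediate
14 | tributyl(iodomethyl)stannane | CCCC[Sn](CCCC)(CCCC)CI | starting material
15 | potassium (1R,4S)-3,5,5-trimethyl-4-[2-(2-methyl-1,3-dioxolan-2-yl)ethyl]cyclohex-2-en-1-olate (formed in situ) | CC2(CC[C@H]1C(C)(C)C[C@@H]([O-])C=C1C)OCCO2.[K+] | intermediate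
16 | tributyl({[(1R,4S)-3,5,5-trimethyl-4-[2-(2-methyl-1,3-dioxolan-2-yl)ethyl]cyclohex-2-en-1-yl]oxy}methyl)stannane | CC2(CC[C@H]1C(C)(C)C[C@@H](OC[Sn](CCCC)(CCCC)CCCC)C=C1C)OCCO2 | intermediate
17 | ({[(1R,4S)-3,5,5-trimethyl-4-[2-(2-methyl-1,3-dioxolan-2-yl)ethyl]cyclohex-2-en-1-yl]oxy}methyl)lithium (formed in situ) | CC2(CC[C@H]1C(C)(C)C[C@@H](OC[Li])C=C1C)OCCO2 | intermediate
18 | [(1R,6S)-1,5,5-trimethyl-6-[2-(2-methyl-1,3-dioxolan-2-yl)ethyl]cyclohex-2-en-1-yl]methanol (CH2OH cis to the chain) | CC2(CC[C@H]1C(C)(C)CC=C[C@@]1(C)CO)OCCO2 | intermediate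
19 | [(1R,2S)-1,3,3-trimethyl-2-[2-(2-methyl-1,3-dioxolan-2-yl)ethyl]cyclohexyl]methanol | CC2(CC[C@H]1C(C)(C)CCC[C@@]1(C)CO)OCCO2 | intermediate
20 | (1R,2S)-1,3,3-trimethyl-2-[2-(2-methyl-1,3-dioxolan-2-yl)ethyl]cyclohexane-1-carbaldehyde | CC2(CC[C@H]1C(C)(C)CCC[C@@]1(C)C=O)OCCO2 | intermediate
21 | (R)-citronellol, (3R)-3,7-dimethyloct-6-en-1-ol | CC(C)=CCC[C@@H](C)CCO | starting material
22 | tert-butyl{[(3R)-3,7-dimethyloct-6-en-1-yl]oxy}diphenylsilane | CC(C)=CCC[C@@H](C)CCO[Si](c1ccccc1)(c1ccccc1)C(C)(C)C | intermediate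
23 | (4R)-6-[(tert-butyldiphenylsilyl)oxy]-4-methylhexanoic acid | OC(=O)CC[C@@H](C)CCO[Si](c1ccccc1)(c1ccccc1)C(C)(C)C | intermediate
24 | tert-butyl{[(3S)-5-iodo-3-methylpentyl]oxy}diphenylsilane | ICC[C@@H](C)CCO[Si](c1ccccc1)(c1ccccc1)C(C)(C)C | intermediate
25 | {(3R)-5-[(tert-butyldiphenylsilyl)oxy]-3-methylpentyl}lithium (formed in situ) | [Li]CC[C@@H](C)CCO[Si](c1ccccc1)(c1ccccc1)C(C)(C)C | intermediate
26 | (4R)-6-[(tert-butyldiphenylsilyl)oxy]-4-methyl-1-{(1R,2S)-1,3,3-trimethyl-2-[2-(2-methyl-1,3-dioxolan-2-yl)ethyl]cyclohexyl}hexan-1-ol (C9 epimers) | CC2(CC[C@H]1C(C)(C)CCC[C@@]1(C)C(O)CC[C@@H](C)CCO[Si](c3ccccc3)(c3ccccc3)C(C)(C)C)OCCO2 | intermediate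
27 | (4R)-6-[(tert-butyldiphenylsilyl)oxy]-4-methyl-1-{(1R,2S)-1,3,3-trimethyl-2-[2-(2-methyl-1,3-dioxolan-2-yl)ethyl]cyclohexyl}hexan-1-one | CC2(CC[C@H]1C(C)(C)CCC[C@@]1(C)C(=O)CC[C@@H](C)CCO[Si](c3ccccc3)(c3ccccc3)C(C)(C)C)OCCO2 | intermediate
28 | (4R)-6-hydroxy-4-methyl-1-{(1R,2S)-1,3,3-trimethyl-2-[2-(2-methyl-1,3-dioxolan-2-yl)ethyl]cyclohexyl}hexan-1-one | CC2(CC[C@H]1C(C)(C)CCC[C@@]1(C)C(=O)CC[C@@H](C)CCO)OCCO2 | intermediate
29 | (3R)-3-methyl-6-oxo-6-{(1R,2S)-1,3,3-trimethyl-2-[2-(2-methyl-1,3-dioxolan-2-yl)ethyl]cyclohexyl}hexanal (formed in situ) | CC2(CC[C@H]1C(C)(C)CCC[C@@]1(C)C(=O)CC[C@@H](C)CC=O)OCCO2 | intermediate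
30 | (3R)-3-methyl-6-oxo-6-{(1R,2S)-1,3,3-trimethyl-2-[2-(2-methyl-1,3-dioxolan-2-yl)ethyl]cyclohexyl}hexanoic acid | CC2(CC[C@H]1C(C)(C)CCC[C@@]1(C)C(=O)CC[C@@H](C)CC(O)=O)OCCO2 | intermediate
31 | (S)-solketal, [(4S)-2,2-dimethyl-1,3-dioxolan-4-yl]methanol | OC[C@H]1COC(C)(C)O1 | starting material
32 | [(4R)-2,2-dimethyl-1,3-dioxolan-4-yl]methyl (3R)-3-methyl-6-oxo-6-{(1R,2S)-1,3,3-trimethyl-2-[2-(2-methyl-1,3-dioxolan-2-yl)ethyl]cyclohexyl}hexanoate | CC2(CC[C@H]1C(C)(C)CCC[C@@]1(C)C(=O)CC[C@@H](C)CC(=O)OC[C@H]3COC(C)(C)O3)OCCO2 | intermediate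
33 | (2R)-2,3-dihydroxypropyl (3R)-3-methyl-6-oxo-6-[(1R,2S)-1,3,3-trimethyl-2-(3-oxobutyl)cyclohexyl]hexanoate | CC(=O)CC[C@H]1C(C)(C)CCC[C@@]1(C)C(=O)CC[C@@H](C)CC(=O)OC[C@H](O)CO | intermediate
34 | (2R)-3-acetoxy-2-hydroxypropyl (3R)-3-methyl-6-oxo-6-[(1R,2S)-1,3,3-trimethyl-2-(3-oxobutyl)cyclohexyl]hexanoate | CC(=O)CC[C@H]1C(C)(C)CCC[C@@]1(C)C(=O)CC[C@@H](C)CC(=O)OC[C@H](O)COC(C)=O | target

## Step count and main risks

Total step count: 24. Longest linear sequence: 21 steps (steps 1–14, then 18–24); the side-chain branch is steps 15–17.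

Three steps most likely to fail:

1. Step 12 (Wittig–Still shift). The [1,2]-shift or plain protonation of the carbanion may win, because the reactive conformer needs the C2–O bond pseudoaxial on the face that also carries the axial C4 methyl, and the carbon terminus is fully substituted. The fallback sets out from cis-alcohol 13. Heating 13 with N,N-dimethylformamide dimethyl acetal in xylene (about 140 °C, methanol distilled off) should give the mixed formamide acetal F1, which loses methanol and rearranges in a thermal, suprafacial [2,3]-shift to the β,γ-unsaturated dimethylamide F2, with C9 installed on C10 at the carboxamide level on the same face as the departing oxygen. Hydrogenation (H2, Pd/C) gives the saturated amide F3. Addition of alkyllithium 25 (generated as in step 18) to F3 forms a stable tetrahedral adduct that collapses on work-up to ketone 27, where the route is rejoined; steps 11–14, 18 and 19 are then not needed.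

2. Step 10 (catalyst-controlled reduction). Facial selectivity may be poor if the substrate opposes the catalyst, since both faces of the enone are hindered, giving much of the trans epimer. The fallback sets out from enone 12. Reduction without a chiral reagent (NaBH4, CeCl3·7H2O, MeOH, −78 °C) gives both epimers, which are separated by chromatography; the cis alcohol 13 is used directly. The trans alcohol F4 is inverted by a Mitsunobu reaction (4-nitrobenzoic acid, PPh3, diisopropyl azodicarboxylate, THF) to the cis 4-nitrobenzoate F5, and methanolysis (K2CO3, MeOH) returns the route to 13.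

3. Step 23 (acidic unmasking next to the glyceryl ester). Acid may cause acyl migration between the glycerol oxygens, which scrambles the position and configuration of the glyceride, and may promote aldol condensation of the 1,6-diketone; the later selective acetylation depends on a clean diol. The fallback sets out from acid 30. Hydrolysis of the ketal alone (1 M HCl, THF, 0 °C) gives the diketo acid F6, with no glyceride present to migrate. Commercial (R)-glycidol is acetylated (Ac2O, pyridine) to (S)-glycidyl acetate F7. Opening of F7 at its terminal carbon by the carboxylic acid of F6, with (salen)Co(OAc) as catalyst and i-Pr2NEt at rt, should give the 1,3-diacylglycerol with the free secondary hydroxyl directly, which is target 34; the acetonide stage and the selective acetylation are avoided.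

Further compounds
F1 | step 12 | 1-methoxy-N,N-dimethyl-1-{[(1R,4S)-3,5,5-trimethyl-4-[2-(2-methyl-1,3-dioxolan-2-yl)ethyl]cyclohex-2-en-1-yl]oxy}methanamine (mixed formamide acetal of 13) | CC2(CC[C@H]1C(C)(C)C[C@@H](OC(OC)N(C)C)C=C1C)OCCO2
F2 | step 12 | (1R,6S)-N,N,1,5,5-pentamethyl-6-[2-(2-methyl-1,3-dioxolan-2-yl)ethyl]cyclohex-2-ene-1-carboxamide | CC2(CC[C@H]1C(C)(C)CC=C[C@@]1(C)C(=O)N(C)C)OCCO2
F3 | step 12 | (1R,2S)-N,N,1,3,3-pentamethyl-2-[2-(2-methyl-1,3-dioxolan-2-yl)ethyl]cyclohexane-1-carboxamide | CC2(CC[C@H]1C(C)(C)CCC[C@@]1(C)C(=O)N(C)C)OCCO2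
F4 | step 10 | (1S,4S)-3,5,5-trimethyl-4-[2-(2-methyl-1,3-dioxolan-2-yl)ethyl]cyclohex-2-en-1-ol (OH trans to the chain) | CC2(CC[C@H]1C(C)(C)C[C@H](O)C=C1C)OCCO2
F5 | step 10 | (1R,4S)-3,5,5-trimethyl-4-[2-(2-methyl-1,3-dioxolan-2-yl)ethyl]cyclohex-2-en-1-yl 4-nitrobenzoate | CC2(CC[C@H]1C(C)(C)C[C@@H](OC(=O)c3ccc(cc3)[N+](=O)[O-])C=C1C)OCCO2
F6 | step 23 | (3R)-3-methyl-6-oxo-6-[(1R,2S)-1,3,3-trimethyl-2-(3-oxobutyl)cyclohexyl]hexanoic acid | CC(=O)CC[C@H]1C(C)(C)CCC[C@@]1(C)C(=O)CC[C@@H](C)CC(O)=O
F7 | step 23 | (S)-glycidyl acetate, [(2S)-oxiran-2-yl]methyl acetate | CC(=O)OC[C@@H]1CO1
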